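The heptane chain carries the guaiacyl ring on C1 and hydroxyls on C3 and C5. Tying O5 to C1 and raising C3 to a ketone folds C1–C5 into a 2,3-dihydro-4H-pyran-4-one whose C1 is the electrophilic β-carbon of a vinylogous ester. Everything rests on the disconnection between C1 and the guaiacyl ipso carbon. Rhodium-catalysed 1,4-addition of a guaiacyl boronic acid to the enantioenriched pyranone, itself one hetero-Diels–Alder step from a syringylpropanal, unites both halves. The new aryl group makes the temporary O5–C1 bond benzylic, so hydrogenolysis unzips the ring along with both benzyl ethers, and the freed C5 hydroxyl directs syn reduction at C3.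

Key step: step 4

Remark on numbering: heptane C1 bears the guaiacyl ring and C7 the syringyl ring; the target is the (3S,5R) diol, which is the 3,5-syn diol.
Assumption: the Ti–(S)-BINOLate complex is taken to direct attack to the Si face of aldehyde 4, as in the related allylation with the same complex; if the sense proves opposite, (R)-BINOL is used instead.

Step 1
Reactants: 1 4-bromo-2,6-dimethoxyphenol
Product: 2 2-(benzyloxy)-5-bromo-1,3-dimethoxybenzene
Conditions: BnBr, K2CO3, DMF, 50 °C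
Reagents that add atoms: benzyl bromide, BrCc1ccccc1
Why: Williamson etherification of the acidic phenol; benzyl is chosen because it leaves in the same hydrogenolysis that later opens the temporary ring.

Step 2
Reactants: 2 2-(benzyloxy)-5-bromo-1,3-dimethoxybenzene; 3 prop-2-en-1-ol (allyl alcohol)
Product: 4 3-[4-(benzyloxy)-3,5-dimethoxyphenyl]propanal
Conditions: Pd(OAc)2 (cat.), P(o-tol)3 (cat.), n-Bu4NCl, NaHCO3, DMF, 100 °C
Reagents that add atoms: none
Why: Heck arylation of an allylic alcohol (Jeffery conditions): carbopalladation at the terminal carbon, β-hydride elimination towards the carbinol, then tautomerisation of the enol should give the saturated aldehyde.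

Step 3
Reactants: 4 3-[4-(benzyloxy)-3,5-dimethoxyphenyl]propanal; 5 (E)-1-methoxy-3-(trimethylsilyloxy)buta-1,3-diene (Danishefsky's diene)
Product: 7 (2R)-2-{2-[4-(benzyloxy)-3,5-dimethoxyphenyl]ethyl}-2,3-dihydro-4H-pyran-4-one, via silylated aldol adduct (1E,5R)-7-[4-(benzyloxy)-3,5-dimethoxyphenyl]-1-methoxy-5-(trimethylsilyloxy)hept-1-en-3-one 6 (not isolated)
Conditions: (S)-BINOL (20 mol %), Ti(OiPr)4 (10 mol %), 4 Å MS, Et2O, −20 °C; then TFA, CH2Cl2, 0 °C
Reagents that add atoms: none
Why: Catalytic asymmetric formal hetero-Diels–Alder reaction (Mukaiyama aldol, then acid-induced 6-endo oxa-Michael closure with loss of methanol), in which the chiral titanium BINOLate shields one aldehyde face so that Si-face attack sets pyran C2 (heptane C5) as R.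

Step 4
Reactants: 7 (2R)-2-{2-[4-(benzyloxy)-3,5-dimethoxyphenyl]ethyl}-2,3-dihydro-4H-pyran-4-one; 8 [4-(benzyloxy)-3-methoxyphenyl]boronic acid
Product: 9 (2S,6R)-2-[4-(benzyloxy)-3-methoxyphenyl]-6-{2-[4-(benzyloxy)-3,5-dimethoxyphenyl]ethyl}oxan-4-one (2,6-trans)
Conditions: [Rh(cod)2]BF4 (5 mol %), 8 (2 equiv), dioxane–H2O (10:1), 90 °C, no added base
Reagents that add atoms: none
Why: Transmetalation of 8 to the cationic Rh(I) centre gives an aryl–rhodium species that carbometalates the C5=C6 bond of 7, delivering the guaiacyl ipso carbon to C6 (heptane C1, the β-carbon of the vinylogous ester), and water protonates the resulting oxa-π-allyl rhodium enolate to release ketone 9 and a Rh–OH species that re-enters the cycle. The closest known reaction type is the Hayashi–Miyaura 1,4-addition of arylboronic acids, which has been applied to sugar-derived 2,3-dihydro-4H-pyran-4-ones to make aryl C-glycosides. No ring is closed; the pyranone ring made in step 3 serves only as a temporary O5–C1 tether. The one new stereocentre, C2 of 9, should arise from axial attack on the half-chair anti to the pseudo-equatorial side chain of 7 (2,6-trans), but either epimer is serviceable because step 5 turns this carbon into a CH2 group. The step needs 1,4- over 1,2-regioselectivity, secured by the soft aryl–rhodium nucleophile and the polarisation of the enone by O1, and it needs retention of the C5 configuration, secured by base-free conditions that avoid E1cB opening of the ring at the alkyl-bearing C–O bond. Fast protonolysis in the aqueous medium should outrun β-alkoxide elimination, so that no acyclic enone is exposed to a second arylation.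

Step 5
Reactants: 9 (2S,6R)-2-[4-(benzyloxy)-3-methoxyphenyl]-6-{2-[4-(benzyloxy)-3,5-dimethoxyphenyl]ethyl}oxan-4-one
Product: 11 (5R)-5-hydroxy-1-(4-hydroxy-3-methoxyphenyl)-7-(4-hydroxy-3,5-dimethoxyphenyl)heptan-3-one, via bis-phenol (2S,6R)-2-(4-hydroxy-3-methoxyphenyl)-6-[2-(4-hydroxy-3,5-dimethoxyphenyl)ethyl]oxan-4-one 10 (not isolated)
Conditions: H2 (4 atm), 20% Pd(OH)2/C, MeOH–AcOH (10:1), rt
Reagents that add atoms: none
Why: Catalytic hydrogenolysis removes the aryl benzyl ethers first to give 10, whose ring C2–O bond is a benzylic ether para to a free phenol and β to the ketone, so direct benzylic C–O hydrogenolysis and acid-assisted retro-oxa-Michael opening with alkene saturation converge on 11, while the non-benzylic C5–O bond keeps its R configuration and the transient C2 centre is erased.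

Step 6
Reactants: 11 (5R)-5-hydroxy-1-(4-hydroxy-3-methoxyphenyl)-7-(4-hydroxy-3,5-dimethoxyphenyl)heptan-3-one
Product: 13 (3S,5R)-1-(4-hydroxy-3-methoxyphenyl)-7-(4-hydroxy-3,5-dimethoxyphenyl)heptane-3,5-diol, via diethylboron chelate (5R)-5-[(diethylboranyl)oxy]-1-(4-hydroxy-3-methoxyphenyl)-7-(4-hydroxy-3,5-dimethoxyphenyl)heptan-3-one 12 (not isolated)
Conditions: Et2BOMe (1.5 equiv), THF–MeOH (4:1), −78 °C; NaBH4, −78 °C; pH 7 buffer, then repeated co-evaporation with MeOH
Reagents that add atoms: none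
Why: Narasaka–Prasad reduction, in which boron locks the β-hydroxy ketone as a six-membered chelate with the C5 side chain pseudo-equatorial and external hydride attacks axially, should give the 3,5-syn diol, that is 3S from 5R; the non-oxidative work-up spares the electron-rich phenols.

Compound list
1 | 4-bromo-2,6-dimethoxyphenol | COc1cc(Br)cc(OC)c1O | starting material
2 | 2-(benzyloxy)-5-bromo-1,3-dimethoxybenzene | COc1cc(Br)cc(OC)c1OCc1ccccc1 | intermediate
3 | prop-2-en-1-ol (allyl alcohol) | C=CCO | starting material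
4 | 3-[4-(benzyloxy)-3,5-dimethoxyphenyl]propanal | COc1cc(CCC=O)cc(OC)c1OCc1ccccc1 | intermediate
5 | (E)-1-methoxy-3-(trimethylsilyloxy)buta-1,3-diene (Danishefsky's diene) | CO/C=C/C(=C)O[Si](C)(C)C | starting material
6 | (1E,5R)-7-[4-(benzyloxy)-3,5-dimethoxyphenyl]-1-methoxy-5-(trimethylsilyloxy)hept-1-en-3-one | CO/C=C/C(=O)C[C@H](O[Si](C)(C)C)CCc1cc(OC)c(OCc2ccccc2)c(OC)c1 | intermediate
7 | (2R)-2-{2-[4-(benzyloxy)-3,5-dimethoxyphenyl]ethyl}-2,3-dihydro-4H-pyran-4-one | O=C1C[C@@H](CCc2cc(OC)c(OCc3ccccc3)c(OC)c2)OC=C1 | intermediate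
8 | [4-(benzyloxy)-3-methoxyphenyl]boronic acid | COc1cc(B(O)O)ccc1OCc1ccccc1 | starting material
9 | (2S,6R)-2-[4-(benzyloxy)-3-methoxyphenyl]-6-{2-[4-(benzyloxy)-3,5-dimethoxyphenyl]ethyl}oxan-4-one | O=C1C[C@@H](CCc2cc(OC)c(OCc3ccccc3)c(OC)c2)O[C@H](c2ccc(OCc3ccccc3)c(OC)c2)C1 | intermediate
10 | (2S,6R)-2-(4-hydroxy-3-methoxyphenyl)-6-[2-(4-hydroxy-3,5-dimethoxyphenyl)ethyl]oxan-4-one | O=C1C[C@@H](CCc2cc(OC)c(O)c(OC)c2)O[C@H](c2ccc(O)c(OC)c2)C1 | intermediate
11 | (5R)-5-hydroxy-1-(4-hydroxy-3-methoxyphenyl)-7-(4-hydroxy-3,5-dimethoxyphenyl)heptan-3-one | COc1cc(CCC(=O)C[C@H](O)CCc2cc(OC)c(O)c(OC)c2)ccc1O | intermediate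
12 | (5R)-5-[(diethylboranyl)oxy]-1-(4-hydroxy-3-methoxyphenyl)-7-(4-hydroxy-3,5-dimethoxyphenyl)heptan-3-one (boron chelate) | COc1cc(CCC(=O)C[C@H](OB(CC)CC)CCc2cc(OC)c(O)c(OC)c2)ccc1O | intermediate
13 | (3S,5R)-1-(4-hydroxy-3-methoxyphenyl)-7-(4-hydroxy-3,5-dimethoxyphenyl)heptane-3,5-diol | COc1cc(CC[C@H](O)C[C@H](O)CCc2cc(OC)c(O)c(OC)c2)ccc1O | target

Total step count: 6. Longest linear sequence: 6 steps (1 → 2 → 4 → 7 → 9 → 11 → 13).

Steps most likely to fail

Step 5. Once the benzyl ethers are gone, the cyclic benzylic C–O bond may be cleaved too slowly, and forcing the acidity may dehydrate the β-hydroxy ketone.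
- The fallback sets out from 9 and returns at 13. It sets C3 inside the ring and opens the ring by ionic reduction instead.
- DBU in toluene equilibrates 9, by reversible opening at the benzylic C–O bond, to the 2,6-cis ketone (2R,6R)-2-[4-(benzyloxy)-3-methoxyphenyl]-6-{2-[4-(benzyloxy)-3,5-dimethoxyphenyl]ethyl}oxan-4-one F1.
- L-Selectride (THF, −78 °C) attacks the diequatorial chair from the equatorial side and should give the axial alcohol (2R,4R,6R)-2-[4-(benzyloxy)-3-methoxyphenyl]-6-{2-[4-(benzyloxy)-3,5-dimethoxyphenyl]ethyl}oxan-4-ol F2, which corresponds to the 3,5-syn relationship.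
- Et3SiH/BF3·OEt2 (CH2Cl2, −40 °C) ionises the p-alkoxybenzylic C–O bond and reduces the cation to (3S,5R)-1-[4-(benzyloxy)-3-methoxyphenyl]-7-[4-(benzyloxy)-3,5-dimethoxyphenyl]heptane-3,5-diol F3.
- H2 over Pd/C then gives 13.

Step 4. Carbometalation of the electron-rich vinylogous ester may be slow. Protodeboronation of the electron-rich boronic acid, or ring opening by β-alkoxide elimination followed by a second arylation, could then take over.
- The fallback sets out from 7 and returns at 9. It replaces the catalytic boron/rhodium manifold by a stoichiometric organocopper addition with silyl trapping at low temperature.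
- Commercial 1-(benzyloxy)-4-bromo-2-methoxybenzene and Mg (THF) give [4-(benzyloxy)-3-methoxyphenyl]magnesium bromide F4.
- F4 adds to 7 with CuBr·SMe2 and TMSCl (THF, −78 °C) to give the enol ether {[(2S,6R)-2-[4-(benzyloxy)-3-methoxyphenyl]-6-{2-[4-(benzyloxy)-3,5-dimethoxyphenyl]ethyl}-5,6-dihydro-2H-pyran-4-yl]oxy}trimethylsilane F5.
- Work-up with dilute acid hydrolyses F5 to 9.

Step 3. Facial selectivity may be insufficient with an unbranched aliphatic aldehyde that carries Lewis-basic ether groups.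
- The fallback sets out from 4 and returns at 7. It sets C5 by asymmetric hydrogenation rather than by a chiral Lewis acid.
- A Roskamp reaction (ethyl diazoacetate, SnCl2, CH2Cl2) gives ethyl 5-[4-(benzyloxy)-3,5-dimethoxyphenyl]-3-oxopentanoate F6.
- Noyori hydrogenation (Ru–(R)-BINAP, H2, EtOH) gives ethyl (3R)-5-[4-(benzyloxy)-3,5-dimethoxyphenyl]-3-hydroxypentanoate F7.
- MeNH(OMe)·HCl and i-PrMgCl (THF, −20 °C) give (3R)-5-[4-(benzyloxy)-3,5-dimethoxyphenyl]-3-hydroxy-N-methoxy-N-methylpentanamide F8.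
- Excess ethynylmagnesium bromide gives (5R)-7-[4-(benzyloxy)-3,5-dimethoxyphenyl]-5-hydroxyhept-1-yn-3-one F9.
- Gold(I)-catalysed 6-endo-dig cyclisation of the hydroxyl onto the ynone closes 7.

Further compounds
F1 | step 5 | (2R,6R)-2-[4-(benzyloxy)-3-methoxyphenyl]-6-{2-[4-(benzyloxy)-3,5-dimethoxyphenyl]ethyl}oxan-4-one | O=C1C[C@@H](CCc2cc(OC)c(OCc3ccccc3)c(OC)c2)O[C@@H](c2ccc(OCc3ccccc3)c(OC)c2)C1
F2 | step 5 | (2R,4R,6R)-2-[4-(benzyloxy)-3-methoxyphenyl]-6-{2-[4-(benzyloxy)-3,5-dimethoxyphenyl]ethyl}oxan-4-ol | O[C@@H]1C[C@@H](CCc2cc(OC)c(OCc3ccccc3)c(OC)c2)O[C@@H](c2ccc(OCc3ccccc3)c(OC)c2)C1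
F3 | step 5 | (3S,5R)-1-[4-(benzyloxy)-3-methoxyphenyl]-7-[4-(benzyloxy)-3,5-dimethoxyphenyl]heptane-3,5-diol | COc1cc(CC[C@H](O)C[C@H](O)CCc2cc(OC)c(OCc3ccccc3)c(OC)c2)ccc1OCc1ccccc1
F4 | step 4 | [4-(benzyloxy)-3-methoxyphenyl]magnesium bromide | COc1cc([Mg]Br)ccc1OCc1ccccc1
F5 | step 4 | {[(2S,6R)-2-[4-(benzyloxy)-3-methoxyphenyl]-6-{2-[4-(benzyloxy)-3,5-dimethoxyphenyl]ethyl}-5,6-dihydro-2H-pyran-4-yl]oxy}trimethylsilane | C[Si](C)(C)OC1=C[C@@H](c2ccc(OCc3ccccc3)c(OC)c2)O[C@H](CCc2cc(OC)c(OCc3ccccc3)c(OC)c2)C1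
F6 | step 3 | ethyl 5-[4-(benzyloxy)-3,5-dimethoxyphenyl]-3-oxopentanoate | CCOC(=O)CC(=O)CCc1cc(OC)c(OCc2ccccc2)c(OC)c1
F7 | step 3 | ethyl (3R)-5-[4-(benzyloxy)-3,5-dimethoxyphenyl]-3-hydroxypentanoate | CCOC(=O)C[C@H](O)CCc1cc(OC)c(OCc2ccccc2)c(OC)c1
F8 | step 3 | (3R)-5-[4-(benzyloxy)-3,5-dimethoxyphenyl]-3-hydroxy-N-methoxy-N-methylpentanamide | CON(C)C(=O)C[C@H](O)CCc1cc(OC)c(OCc2ccccc2)c(OC)c1
F9 | step 3 | (5R)-7-[4-(benzyloxy)-3,5-dimethoxyphenyl]-5-hydroxyhept-1-yn-3-one | C#CC(=O)C[C@H](O)CCc1cc(OC)c(OCc2ccccc2)c(OC)c1
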